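Retrosynthetic overview
- The target is an ether "dimer" of esculetin. O6 of coumarin ring system A is bonded to C5 of coumarin ring system B, and both halves come from one commercial coumarin, isoscopoletin 1.
- Electrophile for ring system B: 1 → 2 (iodination at C5, ortho to the free 6-OH) → 3 (O-methylation).
- Key disconnection is the C5–O6' diaryl ether, made by Ullmann coupling 3 + 1 → 4. The last disconnection is the three O–CH3 bonds, cleaved with BBr3: 4 → 5 → 6.
- Ring formation: none. All four rings (two benzene, two pyranone) are already present in 1.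

Assumption: the SMILES has no stereocentre and the diaryl ether rotates freely, so the target is achiral and needs no enantiocontrol.

Step 1
Reactants: 1 isoscopoletin (6-hydroxy-7-methoxy-2H-chromen-2-one)
Product: 2 5-iodoisoscopoletin (6-hydroxy-5-iodo-7-methoxy-2H-chromen-2-one)
Conditions: NIS (1.05 equiv), TsOH·H2O (10 mol %), MeCN, 0 °C to rt, dark
Reagents that add atoms: N-iodosuccinimide (NIS), O=C1CCC(=O)N1I
Why: Electrophilic aromatic iodination is governed by the free 6-OH, whose para position (C8a) and second ortho position (C7) are substituted, so iodine enters at C5 just as isovanillin is halogenated at C2 between its OH and the acceptor-bearing carbon, while the weaker 7-OMe director leaves C8 and C3 untouched at one equivalent of NIS, and no stereocentre is created.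

Step 2
Reactants: 2 5-iodoisoscopoletin
Product: 3 5-iodoscoparone (5-iodo-6,7-dimethoxy-2H-chromen-2-one)
Conditions: MeI (1.5 equiv), K2CO3 (1.5 equiv), acetone, reflux
Reagents that add atoms: iodomethane (MeI), CI
Why: Williamson ether synthesis (SN2 of the potassium phenoxide on MeI) caps the only acidic OH so that 3 cannot act as a nucleophile in the coupling, and anhydrous K2CO3 in acetone leaves the lactone and the aryl iodide untouched.

Step 3
Reactants: 3 5-iodoscoparone; 1 isoscopoletin (1.2 equiv)
Product: 4 trimethyl ether of the target (6,7-dimethoxy-5-[(7-methoxy-2-oxo-2H-chromen-6-yl)oxy]-2H-chromen-2-one)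
Conditions: CuI (10 mol %), picolinic acid (20 mol %), K3PO4 (2.0 equiv), DMSO, 90 °C, Ar, 24 h; then 1 M HCl work-up
Reagents that add atoms: none
Why: In this Ullmann diaryl ether synthesis the monovalent copper picolinate binds the phenoxide of 1, activates the only C–I bond present (C5 of 3, helped by the ortho vinylogous lactone carbonyl) and forms the C5–O6' bond with a ligand suited to ortho-substituted partners, and any lactone opened by base recloses on the acidic work-up.

Step 4
Reactants: 4 trimethyl ether of the target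
Product: 6 6,7-dihydroxy-5-[(7-hydroxy-2-oxo-2H-chromen-6-yl)oxy]-2H-chromen-2-one (target CNP0197949.0), via bromoboron aryloxide 5 (not isolated)
Conditions: BBr3 (8 equiv, 1 M in CH2Cl2), CH2Cl2, −78 °C to rt, 16 h; then ice/H2O, 0 °C
Reagents that add atoms: none
Why: In this Lewis-acid aryl methyl ether cleavage BBr3 complexes each OMe oxygen and bromide removes the methyl group by SN2 to give boron aryloxide 5, which water hydrolyses to the three free phenols, whereas the diaryl ether (no sp3 carbon to attack) and both lactones persist and no stereocentre is involved.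

Compound list
1 | isoscopoletin (6-hydroxy-7-methoxy-2H-chromen-2-one), achiral | COc1cc2oc(=O)ccc2cc1O | starting material
2 | 6-hydroxy-5-iodo-7-methoxy-2H-chromen-2-one, achiral | COc1cc2oc(=O)ccc2c(I)c1O | intermediate
3 | 5-iodo-6,7-dimethoxy-2H-chromen-2-one, achiral | COc1cc2oc(=O)ccc2c(I)c1OC | intermediate
4 | 6,7-dimethoxy-5-[(7-methoxy-2-oxo-2H-chromen-6-yl)oxy]-2H-chromen-2-one, achiral | COc1cc2oc(=O)ccc2c(Oc2cc3ccc(=O)oc3cc2OC)c1OC | intermediate
5 | bromoboron aryloxide: O6 and O7 of ring system B tied in a cyclic B-bromo-1,3,2-dioxaborole, O7 of ring system A carried as OBBr2, achiral | O=c1ccc2cc(Oc3c4OB(Br)Oc4cc4oc(=O)ccc34)c(OB(Br)Br)cc2o1 | intermediate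
6 | 6,7-dihydroxy-5-[(7-hydroxy-2-oxo-2H-chromen-6-yl)oxy]-2H-chromen-2-one, achiral | O=c1ccc2cc(Oc3c(O)c(O)cc4oc(=O)ccc34)c(O)cc2o1 | target

Total step count: 4
Longest linear sequence: 4 (1 → 2 → 3 → 4 → 6). Compound 1 enters twice, in steps 1 and 3.

Steps most likely to fail

First, step 3. Iodide 3 carries two ortho substituents, so the copper cycle may stall or merely remove iodine. The fallback is a metal-free O-arylation through a diaryliodonium salt. It sets out from 3 and comes back to the route at 4.
- Iodide 3 is oxidised with mCPBA and TsOH·H2O in MeCN at 75 °C to the Koser-type reagent 5-[hydroxy(tosyloxy)iodanyl]-6,7-dimethoxy-2H-chromen-2-one F1.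
- F1 is trapped in the same flask by 1,3,5-trimethoxybenzene to give (6,7-dimethoxy-2-oxo-2H-chromen-5-yl)(2,4,6-trimethoxyphenyl)iodonium tosylate F2.
- The potassium phenoxide of 1 (K2CO3, MeCN, 60 °C) then binds to trivalent iodine. Ligand coupling transfers the less electron-rich coumarinyl group, with the trimethoxyphenyl group as the non-transferred dummy, and gives 4.

Second, step 1. The risks are site selectivity (C5 against C8 and C3) and over-iodination. The fallback places carbon at C5 by a reaction that can only go ortho to a free phenol, then exchanges that carbon for iodine. It sets out from 1 and comes back to the route at 3.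
- Duff formylation of 1 (hexamethylenetetramine, TFA, reflux, then aqueous HCl) gives 6-hydroxy-7-methoxy-2-oxo-2H-chromene-5-carbaldehyde F3.
- MeI and K2CO3 in DMF give 6,7-dimethoxy-2-oxo-2H-chromene-5-carbaldehyde F4.
- Pinnick oxidation (NaClO2, NaH2PO4, 2-methyl-2-butene, t-BuOH/H2O) gives 6,7-dimethoxy-2-oxo-2H-chromene-5-carboxylic acid F5.
- Decarboxylative ipso-iodination (I2, K3PO4, MeCN, 100 °C) delivers 3.

Third, step 4. The risks of a threefold demethylation at the very end are incomplete cleavage of the less basic 7-OMe groups, poorly soluble boron chelates, and an air-sensitive catechol during aqueous work-up. The fallback changes the protecting groups to benzyl so that the last operation is a neutral hydrogenolysis. It sets out from 1 and comes back to the route at 6.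
- Compound 1 is demethylated as the simple monomer (BBr3, CH2Cl2) to esculetin (6,7-dihydroxy-2H-chromen-2-one) F6.
- The more acidic 7-OH is benzylated (BnBr 1.0 equiv, K2CO3 1.0 equiv, DMF, rt) to 7-(benzyloxy)-6-hydroxy-2H-chromen-2-one F7.
- Part of F7 is iodinated with NIS as in step 1 to 7-(benzyloxy)-6-hydroxy-5-iodo-2H-chromen-2-one F8.
- F8 is benzylated (BnBr, K2CO3, DMF) to 6,7-bis(benzyloxy)-5-iodo-2H-chromen-2-one F9.
- Coupling of F9 with the rest of F7 (CuI, picolinic acid, K3PO4, DMSO, 90 °C) gives 6,7-bis(benzyloxy)-5-{[7-(benzyloxy)-2-oxo-2H-chromen-6-yl]oxy}-2H-chromen-2-one F10.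
- H2 (1 atm), Pd/C, EtOAc/THF, rt, stopped after uptake of three equivalents to spare the C3–C4 double bonds, gives 6.

Further compounds
F1 | step 3 | 5-[hydroxy(tosyloxy)iodanyl]-6,7-dimethoxy-2H-chromen-2-one | COc1cc2oc(=O)ccc2c(I(O)OS(=O)(=O)c2ccc(C)cc2)c1OC
F2 | step 3 | (6,7-dimethoxy-2-oxo-2H-chromen-5-yl)(2,4,6-trimethoxyphenyl)iodonium tosylate | COc1cc(OC)c([I+]c2c(OC)c(OC)cc3oc(=O)ccc23)c(OC)c1.Cc1ccc(cc1)S(=O)(=O)[O-]
F3 | step 1 | 6-hydroxy-7-methoxy-2-oxo-2H-chromene-5-carbaldehyde | COc1cc2oc(=O)ccc2c(C=O)c1O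
F4 | step 1 | 6,7-dimethoxy-2-oxo-2H-chromene-5-carbaldehyde | COc1cc2oc(=O)ccc2c(C=O)c1OC
F5 | step 1 | 6,7-dimethoxy-2-oxo-2H-chromene-5-carboxylic acid | COc1cc2oc(=O)ccc2c(C(=O)O)c1OC
F6 | step 4 | esculetin (6,7-dihydroxy-2H-chromen-2-one) | O=c1ccc2cc(O)c(O)cc2o1
F7 | step 4 | 7-(benzyloxy)-6-hydroxy-2H-chromen-2-one | O=c1ccc2cc(O)c(OCc3ccccc3)cc2o1
F8 | step 4 | 7-(benzyloxy)-6-hydroxy-5-iodo-2H-chromen-2-one | O=c1ccc2c(I)c(O)c(OCc3ccccc3)cc2o1
F9 | step 4 | 6,7-bis(benzyloxy)-5-iodo-2H-chromen-2-one | O=c1ccc2c(I)c(OCc3ccccc3)c(OCc3ccccc3)cc2o1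
F10 | step 4 | 6,7-bis(benzyloxy)-5-{[7-(benzyloxy)-2-oxo-2H-chromen-6-yl]oxy}-2H-chromen-2-one | O=c1ccc2c(Oc3cc4ccc(=O)oc4cc3OCc3ccccc3)c(OCc3ccccc3)c(OCc3ccccc3)cc2o1
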